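The runs come from a simulation with made-up constants, and the scatter is random.

The coupling partner was charged at 50.0 mM, more than the 40.0 mM of the two substrates together. So if each coupling takes one of each, the substrates are the limiting reagent, and full conversion of them leaves a surplus of 10.0 mM of coupling partner.

| flask | left-handed substrate | right-handed substrate | coupling partner | free catalyst | racemization catalyst | remark | time |
|---|---|---|---|---|---|---|---|
| alpha | 20 mM | 20 mM | 2.5 equiv | 0.13 mol% | 1.1 mol% | the very flask that is asked about, followed so far |  |
| flask | 20 mM | 20 mM | 2.50 equiv | 0.13 mol% | 1.1 mol% |  | 2.5 h |

alpha run (percent of the left-handed substrate and right-handed substrate together charged)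

| time / min | left-handed substrate / % | right-handed substrate / % |
|---|---|---|
| 2.50 | 11.9 | 12.2 |
| 6.00 | 4.5 | 5.2 |
| 12.0 | 1.7 | 1.6 |
| 20.0 | 1.4 | 1.2 |
| 25.0 | 0.6 | 2.5 |

(each reading ± 0.5 percentage points)

* part of the left-handed substrate and right-handed substrate charged together that has reacted at 2.5 h
* excess of left-handed product over right-handed product in the product at 2.5 h
* excess of right-handed substrate over left-handed substrate among what is left of the two at 2.5 h

- free catalyst is single-handed; left-handed substrate and right-handed substrate are mirror images of each other, charged as a racemate, each of them at the stated concentration
- an excess is below zero if the other one leads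

In this flask the two substrates fell side by side, so I took their excess to stay near zero, though the last pair read 0.6 % and 2.5 %. Their sum then stalled, averaging 3.00 % over the last three readings. My first thought was a pseudo-first-order decay under a dying catalyst, but I doubted it, since such a constant takes [coupling partner] as steady, and the coupling partner sinks from 50.0 mM towards 10.0 mM.

So I assumed a rate κ[free catalyst][coupling partner][substrates] and put [coupling partner] = [substrates] + surplus. Integrated, ln([coupling partner]/[substrates]) rises at κ[free catalyst] times the surplus, however far the conversion has gone. The late readings put at 2.01 the whole rise of that logarithm from start to stop, the catalyst budget.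

I had two objections. An equilibrium could give the same stall, and I had no reading of the product to set beside it. The sum may also still have been sinking during those readings, which would make my budget too small. I therefore reckoned on a conversion of 97.0 % or somewhat above. No product was read, so the budget says nothing of the product's excess.

The forecast gave 97 %, 50 % and 3 % for the three questions, the second, in its words, “and this is a guess”.

The flask gave 98.5 %, 93.2 % and 0 % at 2.5 h, the conversion above the 97.0 % that my budget gave.

    left-handed substrate + racemization catalyst ⇌ right-handed substrate + racemization catalyst, rate k1*[racemization catalyst]*[left-handed substrate] forward; the back reaction follows from the equilibrium constant (k = 1800 M⁻¹ s⁻¹)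
    free catalyst → spent catalyst (k = 0.00130 s⁻¹)
    racemization catalyst ⇌ dormant form (K = 0.0740, k = 0.00260 s⁻¹)
    coupling partner + free catalyst + right-handed substrate → free catalyst + right-handed product (k = 890 M⁻² s⁻¹)
    coupling partner + free catalyst + left-handed substrate → free catalyst + left-handed product (k = 26000 M⁻² s⁻¹)

In the flask, free catalyst had a half-life of 8.89 min by its own decay, longer than the early 0.61 min of left-handed substrate under coupling. By 1.25 h free catalyst was down to 0.288 % of its charge, while 21.2 % of the coupling partner's own charge stood. In the neighbour flask with 0.033 mol% of free catalyst and the same surplus, my budget scales to 0.510, which gives a conversion of 76.9 %. The computed flask reached 83.0 %.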